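**Plan**

1. Retrosynthesis: cut both C–Br bonds (each back to an axial alcohol, hence a ketone) and the acetate; then, in one event, the lactone O–C7 bond and the C1–C7a cyclopentane bond; then the two C–CH3 bonds of ring A and the alkyne–C1′ bond (back to 1,4-benzoquinone); finally the C3a–CH2 bond (back to 2-methoxy-5-methylbenzoic acid).
2. Forward: Birch reduction–alkylation of the chiral anisamide gives the C3a quaternary carbon with a butynyl arm; its acetylide adds to benzoquinone, so ring A starts as a symmetric dienone that is desymmetrised and gem-dimethylated; enol ether hydrolysis unmasks the C4 ketone.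
3. A gold-triggered anti-addition across C7a=C7 then closes the cyclopentane and the γ-lactone and expels the auxiliary; hydrogenation, acetylation, double ketone reduction and double invertive bromination finish the route.
4. Enabling feature: C3a carries the lactone carbonyl and the cyclopentane CH2 on opposite faces of the six-membered ring, and the lactone oxygen sits on C7, so a C7a=C7 alkene is at once the ene partner of a 1,6-enyne (alkyne on the C3a tether) and the acceptor for the C3a carboxamide oxygen.
5. Stereochemistry: C3a from the prolinol-ether auxiliary; C7a and C7 from C3a through the tether and anti-addition; C1 from convex-face hydrogenation; C1′ from ligand-controlled desymmetrisation; C4 and C4′ from equatorial hydride delivery followed by SN2 inversion.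

Key step: step 8

Assumption: the facial sense of the auxiliary-controlled alkylation (step 2) is taken as written; if it is the opposite, the enantiomeric auxiliary (commercial) is used and nothing else changes. The enantiomer of the ligand in step 5 (both are commercial) is chosen so that the (4R) enone 14 is formed.

Locants in names: the core is numbered as a hydrindane (C1 side-chain carbon, C3a quaternary carbon, C4, C7 methyl-bearing carbon, C7a), with the lactone written as a 3a,7-carbolactone (carbonyl on C3a, oxygen on C7); ring A of the target is C1′ (carbinol), C3′ (CMe2), C4′ (CHBr).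

**Step 1**
Reactants: 1 2-methoxy-5-methylbenzoic acid; 2 (R)-2-(methoxymethyl)pyrrolidine
Product: 4 (R)-(2-methoxy-5-methylphenyl)[2-(methoxymethyl)pyrrolidin-1-yl]methanone, via 2-methoxy-5-methylbenzoyl chloride 3 (not isolated)
Conditions: (COCl)2, cat. DMF, CH2Cl2, 0 → 23 °C, concentrate; then 2, Et3N, CH2Cl2, 0 °C
Reagents that add atoms: none
Why: Amide formation by acylation of the secondary amine with the acid chloride; no stereocentre is formed and the auxiliary centre is untouched.

**Step 2**
Reactants: 4 benzamide; 5 (4-bromobut-1-yn-1-yl)trimethylsilane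
Product: 7 [(1S)-2-methoxy-5-methyl-1-(4-(trimethylsilyl)but-3-yn-1-yl)cyclohexa-2,5-dien-1-yl][(R)-2-(methoxymethyl)pyrrolidin-1-yl]methanone, via potassium amide enolate 6 (not isolated)
Conditions: K (2.2 equiv), NH3(l)/THF, t-BuOH (1 equiv), −78 °C; piperylene; then 5, −78 → 23 °C
Reagents that add atoms: none
Why: Asymmetric Birch reduction–alkylation of a chiral 2-methoxybenzamide: reduction and C4 protonation give the chelated enolate 6, which the primary bromide should alkylate at C1 on the face away from the pyrrolidine side chain, setting the quaternary centre (1S) under auxiliary control while the methoxy and methyl groups stay on the two remaining double bonds.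

**Step 3**
Reactants: 7 silyl alkyne
Product: 8 [(1S)-1-(but-3-yn-1-yl)-2-methoxy-5-methylcyclohexa-2,5-dien-1-yl][(R)-2-(methoxymethyl)pyrrolidin-1-yl]methanone
Conditions: K2CO3 (cat.), MeOH, 23 °C
Reagents that add atoms: none
Why: Base-catalysed methanolysis of the alkynyl C–Si bond (protodesilylation), to which the enol ether and the amide are inert.

**Step 4**
Reactants: 8 terminal alkyne; 9 1,4-benzoquinone
Product: 12 4-{4-[(1S)-2-methoxy-1-{[(R)-2-(methoxymethyl)pyrrolidin-1-yl]carbonyl}-5-methylcyclohexa-2,5-dien-1-yl]but-1-yn-1-yl}-4-(trimethylsilyloxy)cyclohexa-2,5-dien-1-one, via lithium acetylide 10 (not isolated), via lithium quinol alkoxide 11 (not isolated)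
Conditions: n-BuLi (1.0 equiv), THF, −78 °C; added to 9 (1.5 equiv), THF, −78 °C; then Me3SiCl, −78 → 0 °C
Reagents that add atoms: chlorotrimethylsilane C[Si](C)(C)Cl
Why: 1,2-Addition of a lithium acetylide to a quinone carbonyl followed by O-silylation of the quinol alkoxide; the new carbinol carbon is not yet a stereocentre because its two enone arms are identical.

**Step 5**
Reactants: 12 quinol silyl ether
Product: 14 (4R)-4-{4-[(1S)-2-methoxy-1-{[(R)-2-(methoxymethyl)pyrrolidin-1-yl]carbonyl}-5-methylcyclohexa-2,5-dien-1-yl]but-1-yn-1-yl}-4-(trimethylsilyloxy)cyclohex-2-en-1-one, via silyl dienol ether 13 (not isolated)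
Conditions: Cu(OAc)2 (5 mol %), DTBM-SEGPHOS (5.5 mol %, the antipode that gives the (4R) product), (EtO)2MeSiH (1.1 equiv), toluene, −20 °C; then NaHCO3, MeOH/H2O, 0 °C
Reagents that add atoms: none
Why: Ligand-controlled copper hydride conjugate reduction (asymmetric 1,4-hydrosilylation) that desymmetrises the cross-conjugated dienone: hydride should go to one of the two diastereotopic β-carbons, anti to the bulky silyloxy group, making the carbinol carbon a stereocentre (4R), and the dienol ether 13 shields the product from over-reduction until work-up.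

**Step 6**
Reactants: 14 enone
Product: 16 (4R)-4-{4-[(1S)-2-methoxy-1-{[(R)-2-(methoxymethyl)pyrrolidin-1-yl]carbonyl}-5-methylcyclohexa-2,5-dien-1-yl]but-1-yn-1-yl}-6,6-dimethyl-4-(trimethylsilyloxy)cyclohex-2-en-1-one, via monomethyl enone 15 (not isolated)
Conditions: LiN(i-Pr)2 (1.1 equiv), THF, −78 °C, MeI; then LiN(i-Pr)2 (1.3 equiv), MeI, −78 → 0 °C
Reagents that add atoms: iodomethane CI
Why: Kinetic α′-enolate alkylation of an enone, carried out twice: C6 is the only enolisable position (the γ-carbon is quaternary), so both methyl groups should enter on the saturated arm and place the gem-dimethyl next to the future C4′, with no new stereocentre.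

**Step 7**
Reactants: 16 gem-dimethyl enone
Product: 17 (4R)-4-hydroxy-4-{4-[(1S)-1-{[(R)-2-(methoxymethyl)pyrrolidin-1-yl]carbonyl}-3-methyl-6-oxocyclohex-2-en-1-yl]but-1-yn-1-yl}-6,6-dimethylcyclohex-2-en-1-one
Conditions: 1 M HCl, THF, 0 → 23 °C
Reagents that add atoms: water O
Why: Mild acid hydrolysis of the methyl enol ether to the C4 ketone and of the tertiary silyl ether, under conditions too weak to protonate the trisubstituted alkene; the quaternary carbon blocks conjugation of that alkene.

**Step 8**
Reactants: 17 enyne keto amide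
Product: 19 (4R)-4-hydroxy-6,6-dimethyl-4-{(Z)-[(3aS,7S,7aS)-7-methyl-4-oxohexahydroindene-3a,7-carbolactone-1-ylidene]methyl}cyclohex-2-en-1-one, via iminium ether triflate 18 (not isolated)
Conditions: [(t-Bu)2(biphenyl-2-yl)P]Au(NCMe)SbF6 (5 mol %), 2,6-di-tert-butylpyridinium triflate (1.2 equiv), CH2Cl2, 23 °C; then sat. aq. NaHCO3, THF, 23 °C
Reagents that add atoms: water O
Why: Proposed new method: the cationic monovalent-gold catalyst activates the alkyne, the C7a=C7 alkene attacks its proximal carbon anti to gold (5-exo-dig) to close the cyclopentane, and the tertiary cationic carbon C7 is captured on the opposite face by the carboxamide oxygen (5-endo with respect to the former alkene) to give iminium ether 18 and an alkenylgold that the hindered pyridinium salt protodeaurates; bicarbonate then hydrolyses 18 to the lactone and frees the auxiliary. The closest known reaction types are the gold-catalysed hydroxy-, alkoxy- and acyloxy-cyclisation of 1,6-enynes and the halogen- or proton-induced lactonisation of 1-carboxamidocyclohexa-2,5-dienes with loss of the prolinol auxiliary; termination of the gold process by a tertiary amide oxygen has not been shown. C7a is set because the three-carbon tether on C3a can reach C7a only from its own face (cis-hydrindane), and C7 because the amide sits on the other face of C3a and the addition is anti, so both follow from the auxiliary-set C3a; the Z alkene follows from anti attack and stereoretentive protodeauration. The step needs alkene rather than amide, ketone or hydroxyl attack on the alkyne and 5-exo rather than 6-endo closure: the trisubstituted alkene is the best π-nucleophile and is held over the alkyne by the quaternary centre, and the distal alkyne carbon is shielded by the quaternary carbinol.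

**Step 9**
Reactants: 19 alkylidene keto lactone
Product: 20 (4R)-4-hydroxy-2,2-dimethyl-4-{[(1R,3aS,7S,7aS)-7-methyl-4-oxooctahydroindene-3a,7-carbolactone-1-yl]methyl}cyclohexan-1-one
Conditions: H2 (1 atm), [Ir(cod)(PCy3)(py)]PF6 (10 mol %), CH2Cl2, 23 °C
Reagents that add atoms: none
Why: Hydroxyl-directed homogeneous hydrogenation with the cationic iridium catalyst saturates both alkenes flanking the tertiary allylic alcohol; hydrogen should reach C1 from the convex face of the cis-hydrindane (the face of the lactone carbonyl and H-7a, away from C7 and its methyl), setting C1 (R) with the side chain on the concave face.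

**Step 10**
Reactants: 20 hydroxy diketone
Product: 21 (1R)-3,3-dimethyl-1-{[(1R,3aS,7S,7aS)-7-methyl-4-oxooctahydroindene-3a,7-carbolactone-1-yl]methyl}-4-oxocyclohexyl acetate
Conditions: Ac2O, Sc(OTf)3 (5 mol %), MeCN, −20 °C
Reagents that add atoms: acetic anhydride CC(=O)OC(C)=O
Why: Lewis-acid-catalysed acylation of a hindered tertiary alcohol at low temperature, where the ketones should not form enol acetates; no stereocentre changes.

**Step 11**
Reactants: 21 acetoxy diketone
Product: 22 (1R,4S)-4-hydroxy-1-{[(1R,3aS,4S,7S,7aS)-4-hydroxy-7-methyloctahydroindene-3a,7-carbolactone-1-yl]methyl}-3,3-dimethylcyclohexyl acetate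
Conditions: LiBH(s-Bu)3 (2.5 equiv), THF, −78 °C; then AcOH
Reagents that add atoms: none
Why: Bulky trialkylborohydride reduction of both ketones by equatorial attack: at C4 hydride should come from the open lactone face (the other face is covered by the cis-fused cyclopentane and its axial C7a–C1 bond), and at C4′ it takes the equatorial path in the chair that keeps the side chain equatorial and the acetate axial, so both new alcohols are axial (4S and 4′S), trans to the lactone carbonyl and to the acetate.

**Step 12**
Reactants: 22 diol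
Product: 23 (1R,4R)-4-bromo-1-{[(1R,3aR,4R,7S,7aS)-4-bromo-7-methyloctahydroindene-3a,7-carbolactone-1-yl]methyl}-3,3-dimethylcyclohexyl acetate
Conditions: PPh3, CBr4, toluene, 60–80 °C
Reagents that add atoms: carbon tetrabromide BrC(Br)(Br)Br
Why: Appel reaction (SN2 displacement of the oxyphosphonium by bromide with inversion) at both secondary carbinols, whose axial leaving groups should be replaced to give the two equatorial bromides (4R and 4′R); the lactone carbonyl on C3a disfavours ionisation and skeletal shift at C4.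

**Compound list**

1 | 2-methoxy-5-methylbenzoic acid | COc1ccc(C)cc1C(=O)O | starting material
2 | (R)-2-(methoxymethyl)pyrrolidine | COC[C@H]1CCCN1 | starting material
3 | 2-methoxy-5-methylbenzoyl chloride | COc1ccc(C)cc1C(Cl)=O | intermediate
4 | (R)-(2-methoxy-5-methylphenyl)[2-(methoxymethyl)pyrrolidin-1-yl]methanone | COc1ccc(C)cc1C(=O)N1CCC[C@@H]1COC | intermediate
5 | (4-bromobut-1-yn-1-yl)trimethylsilane | C[Si](C)(C)C#CCCBr | starting material
6 | potassium (2-methoxy-5-methylcyclohexa-2,5-dien-1-ylidene)[(R)-2-(methoxymethyl)pyrrolidin-1-yl]methanolate | COC1=CCC(C)=CC1=C([O-])N1CCC[C@@H]1COC.[K+] | intermediate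
7 | [(1S)-2-methoxy-5-methyl-1-(4-(trimethylsilyl)but-3-yn-1-yl)cyclohexa-2,5-dien-1-yl][(R)-2-(methoxymethyl)pyrrolidin-1-yl]methanone | C[Si](C)(C)C#CCC[C@@]1(C(=O)N2CCC[C@@H]2COC)C(OC)=CCC(C)=C1 | intermediate
8 | [(1S)-1-(but-3-yn-1-yl)-2-methoxy-5-methylcyclohexa-2,5-dien-1-yl][(R)-2-(methoxymethyl)pyrrolidin-1-yl]methanone | C#CCC[C@@]1(C(=O)N2CCC[C@@H]2COC)C(OC)=CCC(C)=C1 | intermediate
9 | 1,4-benzoquinone | O=C1C=CC(=O)C=C1 | starting material
10 | lithium acetylide of 8 | [Li]C#CCC[C@@]1(C(=O)N2CCC[C@@H]2COC)C(OC)=CCC(C)=C1 | intermediate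
11 | lithium alkoxide of the 4-alkynyl-4-hydroxycyclohexa-2,5-dienone (quinol) from 10 and 9 | [Li]OC1(C#CCC[C@@]2(C(=O)N3CCC[C@@H]3COC)C(OC)=CCC(C)=C2)C=CC(=O)C=C1 | intermediate
12 | 4-{4-[(1S)-2-methoxy-1-{[(R)-2-(methoxymethyl)pyrrolidin-1-yl]carbonyl}-5-methylcyclohexa-2,5-dien-1-yl]but-1-yn-1-yl}-4-(trimethylsilyloxy)cyclohexa-2,5-dien-1-one | C[Si](C)(C)OC1(C#CCC[C@@]2(C(=O)N3CCC[C@@H]3COC)C(OC)=CCC(C)=C2)C=CC(=O)C=C1 | intermediate
13 | diethoxy(methyl)silyl dienol ether of 14 (1-silyloxycyclohexa-1,5-diene, 4R) | C[Si](C)(C)O[C@@]1(C#CCC[C@@]2(C(=O)N3CCC[C@@H]3COC)C(OC)=CCC(C)=C2)C=CC(O[Si](C)(OCC)OCC)=CC1 | intermediate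
14 | (4R)-4-{4-[(1S)-2-methoxy-1-{[(R)-2-(methoxymethyl)pyrrolidin-1-yl]carbonyl}-5-methylcyclohexa-2,5-dien-1-yl]but-1-yn-1-yl}-4-(trimethylsilyloxy)cyclohex-2-en-1-one | C[Si](C)(C)O[C@@]1(C#CCC[C@@]2(C(=O)N3CCC[C@@H]3COC)C(OC)=CCC(C)=C2)C=CC(=O)CC1 | intermediate
15 | 6-methyl derivative of 14 (4R; mixture of C6 epimers, C6 left undefined) | C[Si](C)(C)O[C@@]1(C#CCC[C@@]2(C(=O)N3CCC[C@@H]3COC)C(OC)=CCC(C)=C2)C=CC(=O)C(C)C1 | intermediate
16 | (4R)-6,6-dimethyl derivative of 14 | C[Si](C)(C)O[C@@]1(C#CCC[C@@]2(C(=O)N3CCC[C@@H]3COC)C(OC)=CCC(C)=C2)C=CC(=O)C(C)(C)C1 | intermediate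
17 | (4R)-4-hydroxy-4-{4-[(1S)-1-{[(R)-2-(methoxymethyl)pyrrolidin-1-yl]carbonyl}-3-methyl-6-oxocyclohex-2-en-1-yl]but-1-yn-1-yl}-6,6-dimethylcyclohex-2-en-1-one | O[C@@]1(C#CCC[C@@]2(C(=O)N3CCC[C@@H]3COC)C(=O)CCC(C)=C2)C=CC(=O)C(C)(C)C1 | intermediate
18 | iminium ether triflate: 19 with the lactone carbon still bound as C(=N+-pyrrolidinium)–O–C7 | O[C@@]1(/C=C2/CC[C@@]34C(=[N+]5CCC[C@@H]5COC)O[C@@](C)(CCC3=O)[C@@H]24)C=CC(=O)C(C)(C)C1.[O-]S(=O)(=O)C(F)(F)F | intermediate
19 | (4R)-4-hydroxy-6,6-dimethyl-4-{(Z)-[(3aS,7S,7aS)-7-methyl-4-oxohexahydroindene-3a,7-carbolactone-1-ylidene]methyl}cyclohex-2-en-1-one | O[C@@]1(/C=C2/CC[C@@]34C(=O)O[C@@](C)(CCC3=O)[C@@H]24)C=CC(=O)C(C)(C)C1 | intermediate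
20 | (4R)-4-hydroxy-2,2-dimethyl-4-{[(1R,3aS,7S,7aS)-7-methyl-4-oxooctahydroindene-3a,7-carbolactone-1-yl]methyl}cyclohexan-1-one | O[C@@]1(C[C@H]2CC[C@@]34C(=O)O[C@@](C)(CCC3=O)[C@@H]24)CCC(=O)C(C)(C)C1 | intermediate
21 | (1R)-3,3-dimethyl-1-{[(1R,3aS,7S,7aS)-7-methyl-4-oxooctahydroindene-3a,7-carbolactone-1-yl]methyl}-4-oxocyclohexyl acetate | CC(=O)O[C@@]1(C[C@H]2CC[C@@]34C(=O)O[C@@](C)(CCC3=O)[C@@H]24)CCC(=O)C(C)(C)C1 | intermediate
22 | (1R,4S)-4-hydroxy-1-{[(1R,3aS,4S,7S,7aS)-4-hydroxy-7-methyloctahydroindene-3a,7-carbolactone-1-yl]methyl}-3,3-dimethylcyclohexyl acetate | CC(=O)O[C@@]1(C[C@H]2CC[C@@]34C(=O)O[C@@](C)(CC[C@@H]3O)[C@@H]24)CC[C@H](O)C(C)(C)C1 | intermediate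
23 | (1R,4R)-4-bromo-1-{[(1R,3aR,4R,7S,7aS)-4-bromo-7-methyloctahydroindene-3a,7-carbolactone-1-yl]methyl}-3,3-dimethylcyclohexyl acetate (CNP0133010.1) | CC(=O)O[C@@]1(C[C@H]2CC[C@@]34C(=O)O[C@@](C)(CC[C@H]3Br)[C@@H]24)CC[C@@H](Br)C(C)(C)C1 | target

**Totals**

Total step count: 12. Longest linear sequence: 12 steps (from 1).

**Steps most likely to fail**

Step 8 (Proposed new method). What may go wrong: attack of the amide or ketone oxygen on the gold-bound alkyne instead of the alkene, acid-promoted rearrangement of the tertiary propargylic alcohol, or stalling of catalyst turnover at the alkenylgold stage.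

Step 12. What may go wrong: elimination to the alkenes or 1,2-shift instead of substitution at the two neopentylic carbinol carbons, or incomplete reaction at the more shielded C4 hydroxyl. Fallback, setting out from 22: the in-flask oxyphosphonium activation is replaced by isolated sulfonate esters. Tf2O and pyridine in CH2Cl2 at −20 °C should give the bis(triflate) F3, which is displaced with LiBr in acetone (0 → 23 °C) by SN2 inversion at both centres, rejoining the route at 23.

Step 5. What may go wrong: poor discrimination between the two enone arms (low diastereotopic-group selectivity), or competing reduction of the alkyne. Fallback, setting out from 12: both enone arms are reduced with stoichiometric [(Ph3P)CuH]6 (toluene, 23 °C) to the symmetric 4-alkynyl-4-(trimethylsilyloxy)cyclohexanone F1. Diastereoselective deprotonation with C2-symmetric lithium bis(1-phenylethyl)amide in the presence of Me3SiCl (THF, −100 °C; amide enantiomer chosen so that the (R) carbinol centre is formed) gives the silyl enol ether F2, and Saegusa–Ito oxidation (Pd(OAc)2, MeCN, 23 °C) returns the enone, rejoining the route at 14.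

**Further compounds**

F1 | step 5 | symmetric 4-alkynyl-4-(trimethylsilyloxy)cyclohexanone from double conjugate reduction of 12 | C[Si](C)(C)OC1(C#CCC[C@@]2(C(=O)N3CCC[C@@H]3COC)C(OC)=CCC(C)=C2)CCC(=O)CC1
F2 | step 5 | desymmetrised trimethylsilyl enol ether of F1 | C[Si](C)(C)O[C@@]1(C#CCC[C@@]2(C(=O)N3CCC[C@@H]3COC)C(OC)=CCC(C)=C2)CC=C(O[Si](C)(C)C)CC1
F3 | step 12 | bis(triflate) of diol 22 | CC(=O)O[C@@]1(C[C@H]2CC[C@@]34C(=O)O[C@@](C)(CC[C@@H]3OS(=O)(=O)C(F)(F)F)[C@@H]24)CC[C@H](OS(=O)(=O)C(F)(F)F)C(C)(C)C1
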